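**Retrosynthetic overview**

1. Ring B (the pyran) is closed last, by 6-endo hydroalkoxylation of the C1 hydroxyl onto the ynenone of tetraol 27.
2. The C4a–C4 bond comes from a Sonogashira coupling of enol triflate 14 (ring A, 13 skeletal atoms) with terminal enyne 25 (13 atoms).
3. Ring A comes from an intramolecular Claisen condensation of keto-lactone 10 to a cyclohexane-1,3-dione, then C5 chlorination and regioselective O-triflation.
4. The C7/C8/C8a triad comes from a temporary δ-lactone 7: organocatalytic α-hydroxymethylation sets C8a, and OsO4 adds anti to the C8a substituent.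
5. The side chain comes from Brown crotylboration, oxolane closure, chelation-controlled ethynyl addition (carbinol centre) and two-carbon extension. Ring order: oxolane, temporary δ-lactone, ring A, ring B.

Assumption: locants C1–C8a are those of the isochromenone core of the target (C6 ketone, C5–Cl, O2 ring oxygen); the enantiopure catalyst and borane reagent named are purchased.

**Route**

Step 1
Reactants: 1 methyl acetoacetate
Product: 2 methyl 2-(2-methyl-1,3-dioxolan-2-yl)acetate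
Conditions: ethylene glycol, p-TsOH (cat.), toluene, Dean–Stark, reflux
Reagents that add atoms: ethylene glycol, OCCO
Why: Acid-catalysed ketalisation masks the ketone (future C4a) while the ester is untouched.

Step 2
Reactants: 2 methyl 2-(2-methyl-1,3-dioxolan-2-yl)acetate
Product: 3 2-(2-methyl-1,3-dioxolan-2-yl)acetaldehyde
Conditions: iBu2AlH (1.1 equiv), CH2Cl2, −78 °C; aq. KNaC4H4O6 work-up
Reagents that add atoms: none
Why: Low-temperature hydride half-reduction of the ester stops at the aldehyde because the tetrahedral aluminate survives until work-up.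

Step 3
Reactants: 3 2-(2-methyl-1,3-dioxolan-2-yl)acetaldehyde
Product: 5 (2S)-3-[(tert-butyldimethylsilyl)oxy]-2-(2-methyl-1,3-dioxolan-2-yl)propanal, via hydroxymethyl aldehyde 4 (not isolated)
Conditions: 37% aq. HCHO, (R)-α,α-diphenylprolinol trimethylsilyl ether (10 mol%), pH 7 buffer (NaH2PO4/Na2HPO4), toluene, rt; phase cut, dry (Na2SO4); then TBSCl, imidazole, DMAP (cat.), 0 °C to rt
Reagents that add atoms: formaldehyde, C=O; tert-butyldimethylsilyl chloride, CC(C)(C)[Si](C)(C)Cl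
Why: Enamine-catalysed α-hydroxymethylation (organocatalytic cross-aldol): the (R)-catalyst shields one enamine face so formaldehyde adds to the other and sets C8a, and silylation stops retro-aldol and oligomerisation.

Step 4
Reactants: 5 (2S)-3-[(tert-butyldimethylsilyl)oxy]-2-(2-methyl-1,3-dioxolan-2-yl)propanal
Product: 7 (5R)-3-methyl-5-(2-methyl-1,3-dioxolan-2-yl)-5,6-dihydro-2H-pyran-2-one, via Z-enoate 6 (not isolated)
Conditions: (CF3CH2O)2P(O)CH(CH3)CO2Me, KN(SiMe3)2, 18-crown-6, THF, −78 °C; then HF·pyridine, 0 °C to rt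
Reagents that add atoms: methyl 2-[bis(2,2,2-trifluoroethoxy)phosphoryl]propanoate, COC(=O)C(C)P(=O)(OCC(F)(F)F)OCC(F)(F)F
Why: Still–Gennari olefination gives the Z-trisubstituted enoate, and desilylation lets the cis hydroxyl lactonise; C8a is not touched.

Step 5
Reactants: 7 (5R)-3-methyl-5-(2-methyl-1,3-dioxolan-2-yl)-5,6-dihydro-2H-pyran-2-one
Product: 8 (3R,4R,5S)-3,4-dihydroxy-3-methyl-5-(2-methyl-1,3-dioxolan-2-yl)oxan-2-one
Conditions: OsO4 (5 mol%), NMO, citric acid, acetone/H2O, rt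
Reagents that add atoms: N-methylmorpholine N-oxide, C[N+]1([O-])CCOCC1; water, O
Why: Upjohn syn-dihydroxylation occurs on the lactone face anti to the bulky allylic ketal group, which sets C7 and C8 as a cis-diol that ends up cis to the C1 carbon in ring A.

Step 6
Reactants: 8 (3R,4R,5S)-3,4-dihydroxy-3-methyl-5-(2-methyl-1,3-dioxolan-2-yl)oxan-2-one
Product: 9 (3R,4R,5S)-3-methyl-5-(2-methyl-1,3-dioxolan-2-yl)-3,4-bis[(triethylsilyl)oxy]oxan-2-one
Conditions: Et3SiOTf (3 equiv), 2,6-lutidine, CH2Cl2, 0 °C to rt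
Reagents that add atoms: triethylsilyl triflate, CC[Si](CC)(CC)OS(=O)(=O)C(F)(F)F
Why: Silyl triflate silylation protects both the secondary and the hindered tertiary hydroxyl as fluoride-labile ethers.

Step 7
Reactants: 9 (3R,4R,5S)-3-methyl-5-(2-methyl-1,3-dioxolan-2-yl)-3,4-bis[(triethylsilyl)oxy]oxan-2-one
Product: 10 (3R,4R,5S)-5-acetyl-3-methyl-3,4-bis[(triethylsilyl)oxy]oxan-2-one
Conditions: PPTS (0.3 equiv), acetone/H2O (10:1), 45 °C
Reagents that add atoms: water, O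
Why: Mild acid-catalysed ketal hydrolysis frees the methyl ketone while the hindered silyl ethers survive; the acetyl group is already trans to the neighbouring silyloxy group, so C8a has no driving force to epimerise.

Step 8
Reactants: 10 (3R,4R,5S)-5-acetyl-3-methyl-3,4-bis[(triethylsilyl)oxy]oxan-2-one
Product: 11 (4R,5R,6S)-6-(hydroxymethyl)-4-methyl-4,5-bis[(triethylsilyl)oxy]cyclohexane-1,3-dione
Conditions: LiN(SiMe3)2 (2.5 equiv), THF, −78 to 0 °C (inverse addition); AcOH quench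
Reagents that add atoms: none
Why: Intramolecular Claisen (Dieckmann-type) condensation: the kinetic methyl enolate attacks the lactone carbonyl (which has no α-hydrogen), the ring opens to release the C1 alkoxide, and formation of the dione enolate drives ring A closure without touching the stereocentres.

Step 9
Reactants: 11 (4R,5R,6S)-6-(hydroxymethyl)-4-methyl-4,5-bis[(triethylsilyl)oxy]cyclohexane-1,3-dione
Product: 12 (4R,5R,6S)-6-{[(tert-butyldimethylsilyl)oxy]methyl}-4-methyl-4,5-bis[(triethylsilyl)oxy]cyclohexane-1,3-dione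
Conditions: TBSCl, imidazole, DMF, 0 °C; aqueous work-up
Reagents that add atoms: tert-butyldimethylsilyl chloride, CC(C)(C)[Si](C)(C)Cl
Why: Silylation of the primary C1 hydroxyl (any enol silyl ether hydrolyses on work-up) keeps it from reacting in the triflation and coupling.

Step 10
Reactants: 12 (4R,5R,6S)-6-{[(tert-butyldimethylsilyl)oxy]methyl}-4-methyl-4,5-bis[(triethylsilyl)oxy]cyclohexane-1,3-dione
Product: 13 (4S,5R,6R)-4-{[(tert-butyldimethylsilyl)oxy]methyl}-2-chloro-3-hydroxy-6-methyl-5,6-bis[(triethylsilyl)oxy]cyclohex-2-en-1-one (2-chloro-1,3-dione drawn as one enol)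
Conditions: NCS (1.0 equiv), CH2Cl2, 0 °C
Reagents that add atoms: N-chlorosuccinimide, O=C1CCC(=O)N1Cl
Why: Electrophilic chlorination of the enolised 1,3-dione occurs only at the central carbon, which places Cl at C5.

Step 11
Reactants: 13 (4S,5R,6R)-4-{[(tert-butyldimethylsilyl)oxy]methyl}-2-chloro-3-hydroxy-6-methyl-5,6-bis[(triethylsilyl)oxy]cyclohex-2-en-1-one
Product: 14 (4S,5R,6R)-4-{[(tert-butyldimethylsilyl)oxy]methyl}-2-chloro-6-methyl-5,6-bis[(triethylsilyl)oxy]-3-[(trifluoromethanesulfonyl)oxy]cyclohex-2-en-1-one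
Conditions: Tf2O (1.1 equiv), 2,6-lutidine, CH2Cl2, −78 °C
Reagents that add atoms: triflic anhydride, O=S(=O)(OS(=O)(=O)C(F)(F)F)C(F)(F)F
Why: O-sulfonylation of the dione enolate should go to the less hindered, more electron-rich oxygen (on C4a, away from the quaternary α-silyloxy carbon C7), giving the vinylogous acyl triflate with the ketone at C6; this regiochemistry is argued by analogy with 4,4-disubstituted cyclohexane-1,3-diones and is the main uncertainty.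

Step 12
Reactants: 15 (2E)-2-methylbut-2-enal
Product: 16 (3S,4S,5E)-3,5-dimethylhepta-1,5-dien-4-ol
Conditions: (−)-Ipc2B-(E)-crotyl [made in the flask from (E)-but-2-ene, n-BuLi, KOtBu, (−)-Ipc2BOMe, BF3·OEt2], THF/Et2O, −78 °C; then NaOH, H2O2
Reagents that add atoms: (−)-B-[(E)-crotyl]diisopinocampheylborane, C/C=C/CB([C@@H]1C[C@@H]2C[C@H]([C@H]1C)C2(C)C)[C@@H]1C[C@@H]2C[C@H]([C@H]1C)C2(C)C
Why: Brown crotylboration through a chair Zimmerman–Traxler transition state: the E-crotyl unit gives the anti adduct and the isopinocampheyl groups fix the absolute sense, setting the future oxolane C2 and C3.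

Step 13
Reactants: 16 (3S,4S,5E)-3,5-dimethylhepta-1,5-dien-4-ol
Product: 17 (3S,4S,5E)-3,5-dimethylhept-5-ene-1,4-diol
Conditions: 9-BBN (2.2 equiv), THF, 0 °C to rt; then NaOH, H2O2
Reagents that add atoms: hydrogen peroxide, OO
Why: Anti-Markovnikov hydroboration–oxidation with the bulky borane takes the monosubstituted vinyl group and leaves the trisubstituted alkene.

Step 14
Reactants: 17 (3S,4S,5E)-3,5-dimethylhept-5-ene-1,4-diol
Product: 19 (2S,3S)-2-[(2E)-but-2-en-2-yl]-3-methyloxolane, via primary tosylate 18 (not isolated)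
Conditions: TsCl (1.05 equiv), pyridine, 0 °C; then 50 °C
Reagents that add atoms: none
Why: Selective sulfonylation of the primary hydroxyl and intramolecular Williamson etherification (5-exo-tet) close the oxolane with both stereocentres retained, giving the trans-2,3 ring.

Step 15
Reactants: 19 (2S,3S)-2-[(2E)-but-2-en-2-yl]-3-methyloxolane
Product: 20 1-[(2S,3S)-3-methyloxolan-2-yl]ethan-1-one
Conditions: O3, CH2Cl2/MeOH, −78 °C; then Me2S
Reagents that add atoms: ozone, [O-][O+]=O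
Why: Ozonolysis with reductive work-up cleaves the trisubstituted alkene to the methyl ketone without affecting the ring stereocentres.

Step 16
Reactants: 20 1-[(2S,3S)-3-methyloxolan-2-yl]ethan-1-one
Product: 21 (2S)-2-[(2S,3S)-3-methyloxolan-2-yl]but-3-yn-2-ol
Conditions: HC≡CMgBr (2 equiv), THF, −78 °C; aq. NH4Cl
Reagents that add atoms: ethynylmagnesium bromide, C#C[Mg]Br
Why: Cram-chelate Grignard addition: magnesium bridges the ketone and ring oxygens and the acetylide attacks from the face of the C2 hydrogen, giving the (S)-carbinol.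

Step 17
Reactants: 21 (2S)-2-[(2S,3S)-3-methyloxolan-2-yl]but-3-yn-2-ol
Product: 22 (2S,3E)-2-[(2S,3S)-3-methyloxolan-2-yl]-4-(tributylstannyl)but-3-en-2-ol
Conditions: Bu3SnH (1.2 equiv), PdCl2(PPh3)2 (2 mol%), THF, 0 °C
Reagents that add atoms: tributyltin hydride, CCCC[SnH](CCCC)CCCC
Why: Palladium-catalysed syn-hydrostannation puts tin on the terminal carbon, away from the bulky tertiary carbinol, giving the E-vinylstannane.

Step 18
Reactants: 22 (2S,3E)-2-[(2S,3S)-3-methyloxolan-2-yl]-4-(tributylstannyl)but-3-en-2-ol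
Product: 23 (2S,3E)-4-iodo-2-[(2S,3S)-3-methyloxolan-2-yl]but-3-en-2-ol
Conditions: I2 (1.05 equiv), CH2Cl2, 0 °C
Reagents that add atoms: iodine, II
Why: Iododestannylation replaces tin by iodine with retention of the E geometry.

Step 19
Reactants: 23 (2S,3E)-4-iodo-2-[(2S,3S)-3-methyloxolan-2-yl]but-3-en-2-ol
Product: 24 (2S,3E)-2-[(2S,3S)-3-methyloxolan-2-yl]-6-(trimethylsilyl)hex-3-en-5-yn-2-ol
Conditions: HC≡CSiMe3, PdCl2(PPh3)2 (3 mol%), CuI (6 mol%), Et3N, THF, rt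
Reagents that add atoms: ethynyltrimethylsilane, C#C[Si](C)(C)C
Why: Sonogashira coupling of the vinyl iodide proceeds with retention of alkene geometry and tolerates the free tertiary alcohol.

Step 20
Reactants: 24 (2S,3E)-2-[(2S,3S)-3-methyloxolan-2-yl]-6-(trimethylsilyl)hex-3-en-5-yn-2-ol
Product: 25 (2S,3E)-2-[(2S,3S)-3-methyloxolan-2-yl]hex-3-en-5-yn-2-ol
Conditions: K2CO3 (cat.), MeOH, rt
Reagents that add atoms: none
Why: Methanolysis of the alkynylsilane (protodesilylation) frees the terminal alkyne.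

Step 21
Reactants: 14 (4S,5R,6R)-4-{[(tert-butyldimethylsilyl)oxy]methyl}-2-chloro-6-methyl-5,6-bis[(triethylsilyl)oxy]-3-[(trifluoromethanesulfonyl)oxy]cyclohex-2-en-1-one; 25 (2S,3E)-2-[(2S,3S)-3-methyloxolan-2-yl]hex-3-en-5-yn-2-ol
Product: 26 (4S,5R,6R)-4-{[(tert-butyldimethylsilyl)oxy]methyl}-2-chloro-3-{(3E,5S)-5-hydroxy-5-[(2S,3S)-3-methyloxolan-2-yl]hex-3-en-1-yn-1-yl}-6-methyl-5,6-bis[(triethylsilyl)oxy]cyclohex-2-en-1-one
Conditions: Pd(PPh3)4 (5 mol%), CuI (10 mol%), iPr2NEt, degassed THF, 0 °C to rt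
Reagents that add atoms: none
Why: Sonogashira coupling: the vinylogous acyl triflate undergoes fast oxidative addition while the vinyl chloride stays, and the tertiary amine avoids conjugate addition to the ynenone.

Step 22
Reactants: 26 (4S,5R,6R)-4-{[(tert-butyldimethylsilyl)oxy]methyl}-2-chloro-3-{(3E,5S)-5-hydroxy-5-[(2S,3S)-3-methyloxolan-2-yl]hex-3-en-1-yn-1-yl}-6-methyl-5,6-bis[(triethylsilyl)oxy]cyclohex-2-en-1-one
Product: 27 (4S,5R,6R)-2-chloro-5,6-dihydroxy-4-(hydroxymethyl)-3-{(3E,5S)-5-hydroxy-5-[(2S,3S)-3-methyloxolan-2-yl]hex-3-en-1-yn-1-yl}-6-methylcyclohex-2-en-1-one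
Conditions: HF·pyridine, pyridine, THF, 0 °C to rt
Reagents that add atoms: none
Why: Buffered fluoride desilylation removes all three silyl ethers without base, which protects the γ-hydrogen at C8a and the tertiary allylic alcohol.

Step 23
Reactants: 27 (4S,5R,6R)-2-chloro-5,6-dihydroxy-4-(hydroxymethyl)-3-{(3E,5S)-5-hydroxy-5-[(2S,3S)-3-methyloxolan-2-yl]hex-3-en-1-yn-1-yl}-6-methylcyclohex-2-en-1-one
Product: 28 (7R,8R,8aS)-5-chloro-7,8-dihydroxy-3-{(1E,3S)-3-hydroxy-3-[(2S,3S)-3-methyloxolan-2-yl]but-1-en-1-yl}-7-methyl-1,7,8,8a-tetrahydro-6H-isochromen-6-one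
Conditions: Ph3PAuNTf2 (5 mol%), CH2Cl2, 0 °C to rt
Reagents that add atoms: none
Why: Gold-catalysed 6-endo-dig hydroalkoxylation (cycloisomerisation): the C1 hydroxyl attacks the alkyne carbon remote from the enone (the vinylogous Michael position, also stabilised by the vinyl group), closing ring B; the C8 hydroxyl cannot compete because it would form a bridgehead alkene.

**Compound list**

1 | methyl acetoacetate | CC(=O)CC(=O)OC | starting material
2 | methyl 2-(2-methyl-1,3-dioxolan-2-yl)acetate | COC(=O)CC1(C)OCCO1 | intermediate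
3 | 2-(2-methyl-1,3-dioxolan-2-yl)acetaldehyde | O=CCC1(C)OCCO1 | intermediate
4 | (2S)-3-hydroxy-2-(2-methyl-1,3-dioxolan-2-yl)propanal (not isolated) | CC1(OCCO1)[C@@H](CO)C=O | intermediate
5 | (2S)-3-[(tert-butyldimethylsilyl)oxy]-2-(2-methyl-1,3-dioxolan-2-yl)propanal | CC1(OCCO1)[C@@H](CO[Si](C)(C)C(C)(C)C)C=O | intermediate
6 | methyl (2Z,4R)-5-[(tert-butyldimethylsilyl)oxy]-2-methyl-4-(2-methyl-1,3-dioxolan-2-yl)pent-2-enoate (not isolated) | CC1(OCCO1)[C@@H](CO[Si](C)(C)C(C)(C)C)/C=C(/C)C(=O)OC | intermediate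
7 | (5R)-3-methyl-5-(2-methyl-1,3-dioxolan-2-yl)-5,6-dihydro-2H-pyran-2-one | CC2(OCCO2)[C@H]1COC(=O)C(C)=C1 | intermediate
8 | (3R,4R,5S)-3,4-dihydroxy-3-methyl-5-(2-methyl-1,3-dioxolan-2-yl)oxan-2-one | CC2(OCCO2)[C@H]1COC(=O)[C@](C)(O)[C@@H]1O | intermediate
9 | (3R,4R,5S)-3-methyl-5-(2-methyl-1,3-dioxolan-2-yl)-3,4-bis[(triethylsilyl)oxy]oxan-2-one | CC2(OCCO2)[C@H]1COC(=O)[C@](C)(O[Si](CC)(CC)CC)[C@@H]1O[Si](CC)(CC)CC | intermediate
10 | (3R,4R,5S)-5-acetyl-3-methyl-3,4-bis[(triethylsilyl)oxy]oxan-2-one | CC(=O)[C@H]1COC(=O)[C@](C)(O[Si](CC)(CC)CC)[C@@H]1O[Si](CC)(CC)CC | intermediate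
11 | (4R,5R,6S)-6-(hydroxymethyl)-4-methyl-4,5-bis[(triethylsilyl)oxy]cyclohexane-1,3-dione | O=C2CC(=O)[C@](C)(O[Si](CC)(CC)CC)[C@H](O[Si](CC)(CC)CC)[C@@H]2CO | intermediate
12 | (4R,5R,6S)-6-{[(tert-butyldimethylsilyl)oxy]methyl}-4-methyl-4,5-bis[(triethylsilyl)oxy]cyclohexane-1,3-dione | O=C2CC(=O)[C@](C)(O[Si](CC)(CC)CC)[C@H](O[Si](CC)(CC)CC)[C@@H]2CO[Si](C)(C)C(C)(C)C | intermediate
13 | (4S,5R,6R)-4-{[(tert-butyldimethylsilyl)oxy]methyl}-2-chloro-3-hydroxy-6-methyl-5,6-bis[(triethylsilyl)oxy]cyclohex-2-en-1-one (enol form of the 2-chloro-1,3-dione) | OC2=C(Cl)C(=O)[C@](C)(O[Si](CC)(CC)CC)[C@H](O[Si](CC)(CC)CC)[C@@H]2CO[Si](C)(C)C(C)(C)C | intermediate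
14 | (4S,5R,6R)-4-{[(tert-butyldimethylsilyl)oxy]methyl}-2-chloro-6-methyl-5,6-bis[(triethylsilyl)oxy]-3-[(trifluoromethanesulfonyl)oxy]cyclohex-2-en-1-one | FC(F)(F)S(=O)(=O)OC2=C(Cl)C(=O)[C@](C)(O[Si](CC)(CC)CC)[C@H](O[Si](CC)(CC)CC)[C@@H]2CO[Si](C)(C)C(C)(C)C | intermediate
15 | (2E)-2-methylbut-2-enal | C/C=C(\C)C=O | starting material
16 | (3S,4S,5E)-3,5-dimethylhepta-1,5-dien-4-ol | C[C@@H](C=C)[C@H](O)/C(C)=C/C | intermediate
17 | (3S,4S,5E)-3,5-dimethylhept-5-ene-1,4-diol | C[C@@H](CCO)[C@H](O)/C(C)=C/C | intermediate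
18 | (3S,4S,5E)-4-hydroxy-3,5-dimethylhept-5-en-1-yl 4-methylbenzenesulfonate (not isolated) | C[C@@H](CCOS(=O)(=O)c1ccc(C)cc1)[C@H](O)/C(C)=C/C | intermediate
19 | (2S,3S)-2-[(2E)-but-2-en-2-yl]-3-methyloxolane | C[C@H]1CCO[C@@H]1/C(C)=C/C | intermediate
20 | 1-[(2S,3S)-3-methyloxolan-2-yl]ethan-1-one | C[C@H]1CCO[C@@H]1C(C)=O | intermediate
21 | (2S)-2-[(2S,3S)-3-methyloxolan-2-yl]but-3-yn-2-ol | C[C@H]1CCO[C@@H]1[C@@](C)(O)C#C | intermediate
22 | (2S,3E)-2-[(2S,3S)-3-methyloxolan-2-yl]-4-(tributylstannyl)but-3-en-2-ol | C[C@H]1CCO[C@@H]1[C@@](C)(O)/C=C/[Sn](CCCC)(CCCC)CCCC | intermediate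
23 | (2S,3E)-4-iodo-2-[(2S,3S)-3-methyloxolan-2-yl]but-3-en-2-ol | C[C@H]1CCO[C@@H]1[C@@](C)(O)/C=C/I | intermediate
24 | (2S,3E)-2-[(2S,3S)-3-methyloxolan-2-yl]-6-(trimethylsilyl)hex-3-en-5-yn-2-ol | C[C@H]1CCO[C@@H]1[C@@](C)(O)/C=C/C#C[Si](C)(C)C | intermediate
25 | (2S,3E)-2-[(2S,3S)-3-methyloxolan-2-yl]hex-3-en-5-yn-2-ol | C[C@H]1CCO[C@@H]1[C@@](C)(O)/C=C/C#C | intermediate
26 | (4S,5R,6R)-4-{[(tert-butyldimethylsilyl)oxy]methyl}-2-chloro-3-{(3E,5S)-5-hydroxy-5-[(2S,3S)-3-methyloxolan-2-yl]hex-3-en-1-yn-1-yl}-6-methyl-5,6-bis[(triethylsilyl)oxy]cyclohex-2-en-1-one | C[C@H]1CCO[C@@H]1[C@@](C)(O)/C=C/C#CC2=C(Cl)C(=O)[C@](C)(O[Si](CC)(CC)CC)[C@H](O[Si](CC)(CC)CC)[C@@H]2CO[Si](C)(C)C(C)(C)C | intermediate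
27 | (4S,5R,6R)-2-chloro-5,6-dihydroxy-4-(hydroxymethyl)-3-{(3E,5S)-5-hydroxy-5-[(2S,3S)-3-methyloxolan-2-yl]hex-3-en-1-yn-1-yl}-6-methylcyclohex-2-en-1-one | C[C@H]1CCO[C@@H]1[C@@](C)(O)/C=C/C#CC2=C(Cl)C(=O)[C@](C)(O)[C@H](O)[C@@H]2CO | intermediate
28 | (7R,8R,8aS)-5-chloro-7,8-dihydroxy-3-{(1E,3S)-3-hydroxy-3-[(2S,3S)-3-methyloxolan-2-yl]but-1-en-1-yl}-7-methyl-1,7,8,8a-tetrahydro-6H-isochromen-6-one | C[C@H]1CCO[C@@H]1[C@@](C)(O)/C=C/C1=CC2=C(Cl)C(=O)[C@](C)(O)[C@H](O)[C@@H]2CO1 | target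

**Step count and risks**

Total step count: 23 (steps 1–11 ring A fragment, steps 12–20 side-chain fragment, steps 21–23 coupling and endgame).
Longest linear sequence: 14 steps (1–11, then 21–23); the side-chain branch is 12 steps (12–20, then 21–23).

The three steps most likely to fail:

Step 3 (enamine hydroxymethylation of a β-ketal aldehyde; risk of low ee or elimination). The fallback sets the C8a centre with an Evans auxiliary. It sets out from 2 and comes back at 5.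
- LiOH hydrolysis of 2 gives 2-(2-methyl-1,3-dioxolan-2-yl)acetic acid F1.
- Pivaloyl chloride/Et3N, then lithiated (S)-4-benzyl-1,3-oxazolidin-2-one, gives (4S)-4-benzyl-3-[2-(2-methyl-1,3-dioxolan-2-yl)acetyl]-1,3-oxazolidin-2-one F2.
- NaN(SiMe3)2 at −78 °C and benzyl chloromethyl ether alkylate the chelated Z-enolate anti to the benzyl group, giving (4S)-4-benzyl-3-[(2S)-3-(benzyloxy)-2-(2-methyl-1,3-dioxolan-2-yl)propanoyl]-1,3-oxazolidin-2-one F3.
- LiBH4 removes the auxiliary to give (2S)-3-(benzyloxy)-2-(2-methyl-1,3-dioxolan-2-yl)propan-1-ol F4.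
- TBSCl/imidazole gives (2R)-1-(benzyloxy)-3-[(tert-butyldimethylsilyl)oxy]-2-(2-methyl-1,3-dioxolan-2-yl)propane F5.
- H2 over Pd/C gives (2R)-3-[(tert-butyldimethylsilyl)oxy]-2-(2-methyl-1,3-dioxolan-2-yl)propan-1-ol F6.
- Dess–Martin oxidation of F6 gives 5.

Step 8 (Claisen closure onto a hindered lactone; risk of β-elimination of the lactone carboxylate from the C8a enolate). The fallback replaces the lactone by an open-chain Weinreb amide that has no good β-leaving group. It sets out from 9 and comes back at 12.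
- MeNH(OMe)·HCl with iPrMgCl opens 9 to (2R,3R,4S)-5-hydroxy-N-methoxy-N,2-dimethyl-4-(2-methyl-1,3-dioxolan-2-yl)-2,3-bis[(triethylsilyl)oxy]pentanamide F7.
- TBSCl/imidazole gives (2R,3R,4S)-5-[(tert-butyldimethylsilyl)oxy]-N-methoxy-N,2-dimethyl-4-(2-methyl-1,3-dioxolan-2-yl)-2,3-bis[(triethylsilyl)oxy]pentanamide F8.
- PPTS in wet acetone unmasks (2R,3R,4S)-4-acetyl-5-[(tert-butyldimethylsilyl)oxy]-N-methoxy-N,2-dimethyl-2,3-bis[(triethylsilyl)oxy]pentanamide F9.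
- LiN(SiMe3)2 at −78 °C then lets the kinetic methyl enolate acylate on the Weinreb amide, giving 12 directly.

Step 11 (triflation regiochemistry of the unsymmetrical 2-chloro-1,3-dione). The fallback fixes the carbonyl positions without ambiguity and brings in the alkyne by 1,2-addition and oxidative transposition. It sets out from 9 and comes back at 26.
- iBu2AlH at −78 °C reduces 9 to (3R,4R,5S)-3-methyl-5-(2-methyl-1,3-dioxolan-2-yl)-3,4-bis[(triethylsilyl)oxy]oxan-2-ol F10.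
- PPTS in wet acetone gives the keto-lactol 1-[(3S,4R,5R)-6-hydroxy-5-methyl-4,5-bis[(triethylsilyl)oxy]oxan-3-yl]ethan-1-one F11.
- Dibenzylammonium trifluoroacetate effects intramolecular aldol condensation to (4S,5R,6S)-6-(hydroxymethyl)-4-methyl-4,5-bis[(triethylsilyl)oxy]cyclohex-2-en-1-one F12, whose carbonyl is C4a.
- TBSCl/imidazole gives (4S,5R,6S)-6-{[(tert-butyldimethylsilyl)oxy]methyl}-4-methyl-4,5-bis[(triethylsilyl)oxy]cyclohex-2-en-1-one F13.
- PhICl2/pyridine (addition then elimination) gives (4S,5R,6S)-6-{[(tert-butyldimethylsilyl)oxy]methyl}-2-chloro-4-methyl-4,5-bis[(triethylsilyl)oxy]cyclohex-2-en-1-one F14.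
- HC≡CMgBr with CeCl3 adds 1,2 to give (4S,5R,6S)-6-{[(tert-butyldimethylsilyl)oxy]methyl}-2-chloro-1-ethynyl-4-methyl-4,5-bis[(triethylsilyl)oxy]cyclohex-2-en-1-ol (both carbinol epimers) F15.
- Babler–Dauben oxidative 1,3-transposition with C5H5NH[CrO3Cl] gives (4S,5R,6R)-4-{[(tert-butyldimethylsilyl)oxy]methyl}-2-chloro-3-ethynyl-6-methyl-5,6-bis[(triethylsilyl)oxy]cyclohex-2-en-1-one F16.
- Sonogashira coupling of F16 with vinyl iodide 23 (Pd(PPh3)4, CuI, Et3N) gives 26.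

Further compounds
F1 | step 3 | 2-(2-methyl-1,3-dioxolan-2-yl)acetic acid | CC1(CC(=O)O)OCCO1
F2 | step 3 | (4S)-4-benzyl-3-[2-(2-methyl-1,3-dioxolan-2-yl)acetyl]-1,3-oxazolidin-2-one | CC1(CC(=O)N2[C@@H](Cc3ccccc3)COC2=O)OCCO1
F3 | step 3 | (4S)-4-benzyl-3-[(2S)-3-(benzyloxy)-2-(2-methyl-1,3-dioxolan-2-yl)propanoyl]-1,3-oxazolidin-2-one | CC1(OCCO1)[C@H](COCc2ccccc2)C(=O)N3[C@@H](Cc4ccccc4)COC3=O
F4 | step 3 | (2S)-3-(benzyloxy)-2-(2-methyl-1,3-dioxolan-2-yl)propan-1-ol | CC1(OCCO1)[C@H](COCc2ccccc2)CO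
F5 | step 3 | (2R)-1-(benzyloxy)-3-[(tert-butyldimethylsilyl)oxy]-2-(2-methyl-1,3-dioxolan-2-yl)propane | CC1(OCCO1)[C@H](COCc2ccccc2)CO[Si](C)(C)C(C)(C)C
F6 | step 3 | (2R)-3-[(tert-butyldimethylsilyl)oxy]-2-(2-methyl-1,3-dioxolan-2-yl)propan-1-ol | CC1(OCCO1)[C@H](CO)CO[Si](C)(C)C(C)(C)C
F7 | step 8 | (2R,3R,4S)-5-hydroxy-N-methoxy-N,2-dimethyl-4-(2-methyl-1,3-dioxolan-2-yl)-2,3-bis[(triethylsilyl)oxy]pentanamide | CON(C)C(=O)[C@](C)(O[Si](CC)(CC)CC)[C@H](O[Si](CC)(CC)CC)[C@H](CO)C1(C)OCCO1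
F8 | step 8 | (2R,3R,4S)-5-[(tert-butyldimethylsilyl)oxy]-N-methoxy-N,2-dimethyl-4-(2-methyl-1,3-dioxolan-2-yl)-2,3-bis[(triethylsilyl)oxy]pentanamide | CON(C)C(=O)[C@](C)(O[Si](CC)(CC)CC)[C@H](O[Si](CC)(CC)CC)[C@H](CO[Si](C)(C)C(C)(C)C)C1(C)OCCO1
F9 | step 8 | (2R,3R,4S)-4-acetyl-5-[(tert-butyldimethylsilyl)oxy]-N-methoxy-N,2-dimethyl-2,3-bis[(triethylsilyl)oxy]pentanamide | CON(C)C(=O)[C@](C)(O[Si](CC)(CC)CC)[C@H](O[Si](CC)(CC)CC)[C@H](CO[Si](C)(C)C(C)(C)C)C(C)=O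
F10 | step 11 | (3R,4R,5S)-3-methyl-5-(2-methyl-1,3-dioxolan-2-yl)-3,4-bis[(triethylsilyl)oxy]oxan-2-ol (anomers) | CC2(OCCO2)[C@H]1COC(O)[C@](C)(O[Si](CC)(CC)CC)[C@@H]1O[Si](CC)(CC)CC
F11 | step 11 | 1-[(3S,4R,5R)-6-hydroxy-5-methyl-4,5-bis[(triethylsilyl)oxy]oxan-3-yl]ethan-1-one (anomers) | CC(=O)[C@H]1COC(O)[C@](C)(O[Si](CC)(CC)CC)[C@@H]1O[Si](CC)(CC)CC
F12 | step 11 | (4S,5R,6S)-6-(hydroxymethyl)-4-methyl-4,5-bis[(triethylsilyl)oxy]cyclohex-2-en-1-one | O=C2C=C[C@](C)(O[Si](CC)(CC)CC)[C@H](O[Si](CC)(CC)CC)[C@@H]2CO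
F13 | step 11 | (4S,5R,6S)-6-{[(tert-butyldimethylsilyl)oxy]methyl}-4-methyl-4,5-bis[(triethylsilyl)oxy]cyclohex-2-en-1-one | O=C2C=C[C@](C)(O[Si](CC)(CC)CC)[C@H](O[Si](CC)(CC)CC)[C@@H]2CO[Si](C)(C)C(C)(C)C
F14 | step 11 | (4S,5R,6S)-6-{[(tert-butyldimethylsilyl)oxy]methyl}-2-chloro-4-methyl-4,5-bis[(triethylsilyl)oxy]cyclohex-2-en-1-one | O=C2C(Cl)=C[C@](C)(O[Si](CC)(CC)CC)[C@H](O[Si](CC)(CC)CC)[C@@H]2CO[Si](C)(C)C(C)(C)C
F15 | step 11 | (4S,5R,6S)-6-{[(tert-butyldimethylsilyl)oxy]methyl}-2-chloro-1-ethynyl-4-methyl-4,5-bis[(triethylsilyl)oxy]cyclohex-2-en-1-ol (both C1 epimers) | C#CC2(O)C(Cl)=C[C@](C)(O[Si](CC)(CC)CC)[C@H](O[Si](CC)(CC)CC)[C@@H]2CO[Si](C)(C)C(C)(C)C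
F16 | step 11 | (4S,5R,6R)-4-{[(tert-butyldimethylsilyl)oxy]methyl}-2-chloro-3-ethynyl-6-methyl-5,6-bis[(triethylsilyl)oxy]cyclohex-2-en-1-one | C#CC2=C(Cl)C(=O)[C@](C)(O[Si](CC)(CC)CC)[C@H](O[Si](CC)(CC)CC)[C@@H]2CO[Si](C)(C)C(C)(C)C
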